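The readings are calculated for substances that don't exist, and the scatter is random.

| setting | winter | midnight | spring | north-west | north-east | north | south |
|---|---|---|---|---|---|---|---|
| starting material | 0.0037 M (in portions, 2) | 0.0080 M (in portions, 2) | 0.011 M (in portions, 2) | 0.011 M (in portions, 2) | 0.011 M (in portions, 2) | 0.011 M (in portions, 2) | 0.0060 M (in portions, 2) |
| protic impurity | 2.2 mM | 2.2 mM | 2.2 mM | 2.20 mM | 2.20 mM | 2.20 mM | 1.50 mM |
| catalyst | 1 mM | 1 mM | 0.80 mM | 0.60 mM | 0.50 mM | 1.0 mM | 1.0 mM |
| temperature | 39 °C | 47 °C | 39 °C | 50 °C | 35 °C | 50 °C | 35 °C |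
| remark | run made earlier; portions every 8.0 h | run made earlier; portions every 8.0 h | run made earlier; portions every 8.0 h | the portions of starting material follow each other after 4.0 h, the first at the start | the portions of starting material follow each other after 8.0 h, the first at the start | the portions of starting material follow each other after 8.0 h, the first at the start | the portions of starting material follow each other after 8.0 h, the first at the start |
| time |  |  |  | 40 h | 40 h | 40 h | 40 h |

| run | time / h | intermediate / % | target / % | starting material / % |
|---|---|---|---|---|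
| winter | 15.0 | 30 | 2 | 53 |
| winter | 25.0 | 40 | 6 | 32 |
| winter | 30.0 | 41 | 6 | 26 |
| winter | 48.0 | 46 | 8 | 11 |
| midnight | 8.00 | 23 | 4 | 19 |
| midnight | 15.0 | 52 | 5 | 25 |
| midnight | 20.0 | 56 | 7 | 11 |
| midnight | 30.0 | 51 | 6 | 4 |
| spring | 4.00 | 3 | 2 | 38 |
| spring | 8.00 | 13 | 0 | 29 |
| spring | 20.0 | 36 | 2 | 47 |
| spring | 48.0 | 55 | 6 | 13 |

(scatter of a reading: 1.5 percentage points)

* all flasks from highest to lowest amount of intermediate, in percent of the starting material charged, at 40 h (north-west / north-east / north / south)
* the amount of intermediate, in percent of the starting material charged of the flask you put first, at 40 h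
* the amount of intermediate, in percent of the starting material charged of the flask you put last, at 40 h

- no earlier run changes the charge of protic impurity; that part of a forecast is a guess

The target reads 6% at 30.0 h in the midnight run, so we follow the drain on intermediate instead. We count lifetimes of intermediate: N is drain times waiting time, and feed times exp(−N) survives.

1. Drain. In the midnight run, from 20.0 h to 30.0 h, intermediate falls although starting material still feeds it. Counting that feed gives 0.0224 h⁻¹. The winter run, from 30.0 h to 48.0 h, gives 0.0128 h⁻¹.

2. Temperature. Taking the logarithm as straight in temperature, 50 °C lies 3 degrees beyond 47 °C, on a span of 8. So d, the pseudo-first-order drain at 1.0 mM of catalyst and 50 °C, is 0.0277 h⁻¹. We scale it with catalyst.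

3. Feed. Starting material decays at 0.122 h⁻¹ in the midnight run and 0.0476 h⁻¹ in the winter run, hence 0.174 h⁻¹ at 50 °C. Mean entry into intermediate is then 9.75 h in north and 7.75 h in north-west. The spring run, with the same charge, still shows 85.0% at 20.0 h; we take that as feed.

4. Hot flasks. North has N = 0.838, giving 36.8%. North-west has N = 0.536, giving 49.7%.

5. Cold flasks. At 35 °C, decay of 0.0298 h⁻¹ leaves 34.5% starting material. The drain at 1.0 mM is 0.00964 h⁻¹, with a mean wait of 18.0 h. So north-east gives 46.3% and south 42.5%.

6. Weak link: proportion to catalyst. From 20.0 h to 48.0 h the spring drain is 0.0118 h⁻¹, or 0.922 of winter's, at a catalyst ratio of 0.800. That rests on a loss of 15 percentage points with 1.5 points scatter per reading, so it does not separate the ratio from 1. We keep the proportion, and north-west stands above north on it.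

The forecast differs from our reckoning: north-west > north > south > north-east, top 52%, low 32%, holding that north-west, “with less catalyst, should decay less”.

The flasks give north-west > north-east > south > north: 52.0%, 44.9%, 41.2%, 39.4%.

    starting material → intermediate (k = 4.52 × 10⁻⁵ s⁻¹, Ea = 106 kJ mol⁻¹)
    catalyst + intermediate → catalyst + target (k = 0.00729 M⁻¹ s⁻¹, Ea = 53.0 kJ mol⁻¹)
    starting material + protic impurity → quenched substrate (k = 0.00540 M⁻¹ s⁻¹, Ea = 51.0 kJ mol⁻¹)
    target → over-reaction product (k = 5.44 × 10⁻⁵ s⁻¹, Ea = 92.0 kJ mol⁻¹)
    (constants at 50 °C)

Take a flask like north-west with 0.240 mM of catalyst. Its drain is 0.0277 h⁻¹ scaled to 0.00665 h⁻¹, and over the same wait N = 0.214, so we reckon 68.6% intermediate. That flask holds 70.4% intermediate, with 2.32% target and 13.6% over-reaction product.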